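## Analysis of the target

The target is a (2S)-flavanone (rings A, B, C; 5,7-dihydroxy-6-methyl). Its C-8 carries an exocyclic methine that also bears an isopropyl group and ring D, a 3-hydroxy-5-methoxy-4,4,6-trimethylcyclohexa-2,5-dien-1-one (ring D atoms C-1′ to C-6′, the methine on C-2′).

There are two stereocentres, C-2 of ring C (S) and the methine (R). They lie five bonds apart on opposite sides of ring A, so neither can be expected to control the other and each needs its own source of asymmetry.

Ring A is hexasubstituted and carries three oxygens (O-1 on C-8a, O-5, O-7) that must be told apart, because only O-1 closes ring C.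

The sensitive groups are:
- the flavanone: C-2 is lost by base-induced opening to the chalcone, and C-3 is enolisable;
- ring D: an acidic vinylogous acid whose methyl enol ether is one of three possible O-methyl regioisomers;
- the ortho-hydroxybenzyl link to ring D: under acid it can cyclodehydrate onto a ring D carbonyl, and on heating it can fragment by a retro-Michael path.

The hard problems are the methine, a stereocentre flanked by two fully substituted sp2 carbons with no neighbouring handle, and the differentiation of the ring A oxygens.

The strategy rests on one structural feature. O-1, C-8a, C-8, the methine, C-2′ and the carbonyl-level carbon C-1′ are the six atoms O-1, C-8a, C-4a, C-4, C-3 and C-2 of a 4-isopropylcoumarin. In that lactone the methine is a prochiral alkene carbon, O-1 alone is masked as an ester, and the lactone carbonyl is an activated acyl group from which ring D can be grown.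

## Retrosynthetic reasoning

**Benzyl ethers (18 from 17).** The O-5 and O-7 benzyl ethers are removed last. Hydrogenolysis is neutral, which matters because acid threatens the ring D enol ether and the ortho-hydroxybenzyl link, and base threatens C-2. Benzyl is kept throughout for that reason.

**C-2–phenyl bond (17 from 15 and 16).** Ring C is cut between C-2 and the phenyl ring, giving chromone 15 and phenylboronic acid 16. Cutting O-1–C-2 instead would require a reversible, weakly controlled ring closure of an unactivated hydroxy enone, in a molecule whose acidic ring D enol would quench a basic catalyst. A catalyst-controlled, irreversible conjugate arylation sets C-2 independently of the remote methine and tolerates acidic groups.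

**C-2/C-3 and O-1–C-2 of the chromone (15 from 12 by way of 13 and 14).** The two carbons come from an acetylide added to the aldehyde carbon of 12. Oxidation to ynone 14 lets the free O-1 phenol close the pyranone by 6-endo addition. Only O-1 can do so, because O-5 and O-7 are benzylated; this is where the early differentiation of O-1 pays off.

**C-4a–C-4 bond (12 from 10 by way of 11).** C-4a is the only unsubstituted ring A carbon, and it is ortho to the free O-1 phenol. A magnesium phenoxide-directed formylation is chosen over Lewis-acid acylation, which would endanger the benzyl ethers and invite cyclodehydration of the phenol onto ring D.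

**Ring D methyl ether (10 from 9).** The methyl group is placed on O-5′, the enol oxygen flanked by the gem-dimethyl carbon and the methyl-bearing carbon. It is the only one of the three ring D oxygens not next to the bulky methine substituent. Methylation precedes formylation so that C-6′ is no longer a nucleophilic enol carbon.

**Ring D carbon skeleton (9 from 8, and 8 from 5 and 7).** Ring D is cut at C-2′–C-3′ and at C-1′–C-6′, both as Claisen-type bonds.
- C-1′–C-6′ forms first: the ketone enolate of 7 attacks the lactone carbonyl of 5. This makes C-1′ a ketone and releases the O-1 phenol.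
- C-2′–C-3′ forms second, intramolecularly, onto the non-enolisable ester of 8. This is the more congested bond, so it is the one made in a ring closure.
- The methine is β to the carbonyl throughout and is not touched by base.
- Keto ester 7 comes from 6 by double C-methylation.

**Methine C–H bond (5 from 4).** The stereocentre is created by adding hydride to C-4 of coumarin 4. No carbon–carbon bond or ring is formed. The lactone fixes the alkene geometry and holds the enoate planar, which is what a chiral copper hydride catalyst requires. Everything before this step is achiral.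

**Coumarin (4 from 3, and 3 from 1 and 2).** Benzylation of the two free phenols and a Pechmann condensation lead back to 1 and 2. The two free ring positions of 1 are equivalent, but lactonisation can engage two different hydroxyls, so the 6-methyl isomer 3 has to be separated.

## Alternatives that were turned down

**Alternative 1:** Ring A itself is disconnected at C-8–C-8a, C-6–C-7 and C-4a–C-8a. It would be assembled in a Danheiser benzannulation from cyclobutenone A1 and siloxyalkyne A2, which already carries ring D and the methine. Heating would give phenol A3 with free O-8a, silylated O-7 and benzylated O-5.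
- For it: all three ring A oxygens emerge differentiated in one step, and the substitution pattern is dictated by the pericyclic cascade. This is more than the lactone route achieves, which separates O-8a only from O-5 and O-7; that is, however, all the target needs.
- Against it: the methine stereocentre must exist before the key step, as a propargylic carbon of A2 flanked by the ring D vinylogous ester, and the strategy does not say how to make it as one enantiomer. The ynol silyl ether has to be generated next to that electrophilic dienone. The cascade runs hot through two ketenes, with which the ring D enol ether can interfere. A1 and A2 are both multi-step compounds, whereas ring A here comes from a commercial triol in one condensation.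
- Comparison: the benzannulation is the stronger answer to oxygen differentiation. The chosen route offers instead a stereocentre made by catalysis on a two-step substrate.

**Alternative 2:** The bond between C-2′ and the methine is cut and made by a Claisen rearrangement. In enol ether A4, O-3′ of ring D is bound to the silyl-bearing carbinol carbon of an (E)-allylic unit attached to C-8 of the finished flavanone. On heating it would rearrange through a chair to A5, carrying the carbinol configuration over to the methine and leaving an (E)-vinylsilane.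
- For it: the suprafacial, intramolecular transfer is stereochemically very dependable, arguably more predictable than a face-selective hydride addition to a hindered coumarin. It also forms the congested carbon–carbon bond late and convergently.
- Against it: A4 requires O-alkylation of the ring D enolate with a hindered secondary partner, with O-1′/O-3′ and O/C regiochemistry to control. Its carbinol centre must first be made enantiopure. The rearrangement has to break styrene conjugation while joining two heavily substituted carbons, and the (2S) flavanone must survive the heating. A5 then still needs protodesilylation and hydrogenation of a hindered alkene to reach isopropyl.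
- Comparison: against those extra operations after the key step, the chosen route has the isopropyl group in place from the first step and creates only a C–H bond.

**Alternative 3:** Ring D is traced back to an aromatic ring. The gem-dimethyl carbon is formed last, by dearomative C-methylation of the dianion of resorcinol A6, a diarylmethane in which ring D is still a benzene ring, to give dienone A7.
- For it: the methyl ether of ring D is fixed on an arene, so the O-methyl regiochemistry that the chosen route must steer among three enol oxygens is no issue. The symmetry of the ring makes both methyl-bearing carbons equivalent. On this point the alternative is clearly stronger.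
- Against it: the ambident dianion can react at oxygen or at carbon, and the product is a vinylogous acid that can be methylated again. More seriously, the methine of A6 is a doubly benzylic carbon between two electron-rich arenes with four ortho oxygens; it is prone to acid-induced cleavage, and its asymmetric construction is left open.
- Comparison: the chosen route accepts a selectivity question at a late O-methylation, where isomers can be separated and recycled, in exchange for a methine set by an established catalytic reaction.

Key step: step 3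

Remark on the chemistry: the antipodes of the chiral ligands in steps 3 and 11 are written from the facial preference these catalyst classes show with related cyclic acceptors; should the sense be opposite on these substrates, the other antipode is used and nothing else changes.

Remark on the chemistry: ring D compounds are drawn as one enol tautomer; 9 equilibrates with its triketo form, which does not affect the route.

## Steps

Step 1
Reactants: 1 2-methylphloroglucinol; 2 ethyl 4-methyl-3-oxopentanoate
Product: 3 5,7-dihydroxy-6-methyl-4-(propan-2-yl)-2H-chromen-2-one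
Conditions: CF3CO2H, rt → 60 °C; separation of the 6-methyl isomer (crystallisation, then chromatography)
Reagents that add atoms: none
Why: Pechmann condensation; the keto ester attacks one of the two equivalent free ring positions of 1 and the ring closes with loss of ethanol and water. Lactonisation onto the hydroxyl para to the methyl group gives 3, lactonisation onto a hydroxyl next to the methyl group gives the 8-methyl series, so 3 has to be separated and its constitution secured by NOE and HMBC correlations before it is carried on.

Step 2
Reactants: 3 5,7-dihydroxy-6-methyl-4-(propan-2-yl)-2H-chromen-2-one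
Product: 4 5,7-bis(benzyloxy)-6-methyl-4-(propan-2-yl)-2H-chromen-2-one
Conditions: BnBr, K2CO3, Bu4NI (cat.), DMF, 60 °C
Reagents that add atoms: benzyl bromide, BrCc1ccccc1
Why: Williamson ether synthesis on both phenols; the hindered 5-hydroxyl (peri to isopropyl, next to the methyl group) needs the warm dipolar solvent, and the lactone is stable to carbonate.

Step 3
Reactants: 4 5,7-bis(benzyloxy)-6-methyl-4-(propan-2-yl)-2H-chromen-2-one
Product: 5 (4R)-5,7-bis(benzyloxy)-6-methyl-4-(propan-2-yl)-3,4-dihydro-2H-chromen-2-one
Conditions: Cu(OAc)2·H2O (5 mol%), (R)-DTBM-SEGPHOS (5.5 mol%), (EtO)2MeSiH (1.3 equiv), t-BuOH (1.2 equiv), PhMe, 0 °C → rt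
Reagents that add atoms: none
Why: Cu(OAc)2 is reduced by the silane to a bisphosphine-bound monovalent copper hydride, which adds across C-3=C-4 of 4 with hydride going to C-4 and copper to C-3 (a copper enolate); tert-butanol protonates the enolate to release 5 and a copper alkoxide, from which the silane regenerates the hydride. The closest known reaction type is the copper hydride-catalysed asymmetric conjugate reduction of β,β-disubstituted unsaturated lactones and of 4-substituted coumarins. No ring is closed and no skeletal bond is made; the step forms only the C-4–H bond. The new stereocentre at C-4 is controlled by the chiral bisphosphine, which has to deliver hydride to the Re face of C-4 (C-4a > C-3 > isopropyl) to give the (4R) lactone. The selectivity needed is 1,4- over 1,2-addition and no further reduction of the product. The lactone ring secures the first by locking the enoate planar with a fixed alkene geometry, so that the ring A carbon and the isopropyl group are presented to the catalyst unambiguously. Over-reduction of the aryl lactone carbonyl is held back by using only a small excess of silane, a low temperature and a quench at full conversion. The peri benzyloxy group and the branched β-substituent slow hydrocupration, which is why the most active ligand class is chosen.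

Step 4
Reactants: 6 methyl 3-oxopentanoate
Product: 7 methyl 2,2-dimethyl-3-oxopentanoate
Conditions: CH3I (2.5 equiv), K2CO3, acetone, reflux
Reagents that add atoms: iodomethane, CI
Why: Double C-alkylation of a β-keto ester enolate at the doubly activated carbon; after the second methylation that carbon is quaternary, so the only enolisable position left in 7 is the CH2 of the ethyl ketone.

Step 5
Reactants: 5 (4R)-5,7-bis(benzyloxy)-6-methyl-4-(propan-2-yl)-3,4-dihydro-2H-chromen-2-one; 7 methyl 2,2-dimethyl-3-oxopentanoate
Product: 8 methyl (7R)-7-[2,4-bis(benzyloxy)-6-hydroxy-3-methylphenyl]-2,2,4,8-tetramethyl-3,5-dioxononanoate (C-4 epimers and enol forms)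
Conditions: 7 (2.2 equiv), LiN(iPr)2 (2.2 equiv), THF, −78 °C; then 5, −78 → −10 °C; AcOH quench
Reagents that add atoms: none
Why: Crossed Claisen condensation; the kinetic lithium enolate of 7 is C-acylated by the aryl lactone, which opens and releases the O-1 phenoxide, and the second equivalent of enolate is consumed in deprotonating the β-diketone formed. The methine is β to the carbonyl and is not epimerised; 8 may equilibrate with the hemiketal formed by the phenol and is used without storage.

Step 6
Reactants: 8 methyl (7R)-7-[2,4-bis(benzyloxy)-6-hydroxy-3-methylphenyl]-2,2,4,8-tetramethyl-3,5-dioxononanoate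
Product: 9 2-{(1R)-1-[2,4-bis(benzyloxy)-6-hydroxy-3-methylphenyl]-2-methylpropyl}-3,5-dihydroxy-4,4,6-trimethylcyclohexa-2,5-dien-1-one
Conditions: LiN(iPr)2 (3.5 equiv), THF, −78 °C → rt; AcOH quench, cold dilute citric acid wash
Reagents that add atoms: none
Why: Dieckmann (intramolecular Claisen) condensation through the β-diketone dianion; after the phenol and the diketone are deprotonated, the third equivalent of base removes a proton from the CH2 next to the stereocentre, and this carbanion attacks the non-enolisable ester in a 6-exo-trig closure. Loss of methoxide and deprotonation of the cyclic triketone drive the reaction; the work-up is kept cold and only weakly acidic to avoid cyclodehydration of the phenol onto ring D.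

Step 7
Reactants: 9 2-{(1R)-1-[2,4-bis(benzyloxy)-6-hydroxy-3-methylphenyl]-2-methylpropyl}-3,5-dihydroxy-4,4,6-trimethylcyclohexa-2,5-dien-1-one
Product: 10 2-{(1R)-1-[2,4-bis(benzyloxy)-6-hydroxy-3-methylphenyl]-2-methylpropyl}-3-hydroxy-5-methoxy-4,4,6-trimethylcyclohexa-2,5-dien-1-one
Conditions: Me3SiCHN2 (1.05 equiv), PhMe/MeOH 4:1, 0 °C
Reagents that add atoms: trimethylsilyldiazomethane, C[Si](C)(C)C=[N+]=[N-]
Why: O-methylation of a vinylogous acid by a diazoalkane; the acidic trione is methylated far faster than the phenol, and the methyl group should go to O-5′, the only enol oxygen not flanked by the bulky methine substituent. Regioisomeric enol ethers are removed by chromatography and the position of the methyl group is checked by NOE to the neighbouring C-methyl groups.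

Step 8
Reactants: 10 2-{(1R)-1-[2,4-bis(benzyloxy)-6-hydroxy-3-methylphenyl]-2-methylpropyl}-3-hydroxy-5-methoxy-4,4,6-trimethylcyclohexa-2,5-dien-1-one
Product: 12 4,6-bis(benzyloxy)-2-hydroxy-3-[(1R)-1-(2-hydroxy-4-methoxy-3,3,5-trimethyl-6-oxocyclohexa-1,4-dien-1-yl)-2-methylpropyl]-5-methylbenzaldehyde, via hydroxymethyl phenol 11 (not isolated)
Conditions: MgCl2 (3 equiv), Et3N (6 equiv), (CH2O)n (8 equiv), THF, reflux
Reagents that add atoms: formaldehyde (as paraformaldehyde), C=O
Why: Magnesium-mediated ortho-formylation of a phenol; the magnesium phenoxide of O-1 delivers formaldehyde to C-4a, the only free ring position, and the resulting benzylic alkoxide is oxidised by a second formaldehyde in an Oppenauer-type hydride transfer. The conditions are basic and free of Lewis acids, so the benzyl ethers, the enol ether and the methine are not at risk, and ring D is protected as its magnesium enolate.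

Step 9
Reactants: 12 4,6-bis(benzyloxy)-2-hydroxy-3-[(1R)-1-(2-hydroxy-4-methoxy-3,3,5-trimethyl-6-oxocyclohexa-1,4-dien-1-yl)-2-methylpropyl]-5-methylbenzaldehyde
Product: 13 2-{(1R)-1-[2,4-bis(benzyloxy)-6-hydroxy-5-(1-hydroxyprop-2-yn-1-yl)-3-methylphenyl]-2-methylpropyl}-3-hydroxy-5-methoxy-4,4,6-trimethylcyclohexa-2,5-dien-1-one (both carbinol epimers)
Conditions: HC≡CMgBr (5 equiv), THF, −20 °C → rt; aq. NH4Cl
Reagents that add atoms: ethynylmagnesium bromide, C#C[Mg]Br
Why: Grignard 1,2-addition to the aldehyde; the first two equivalents deprotonate the phenol and the ring D enol, whose magnesium enolate is inert to the reagent. The carbinol centre is removed in the next step, and 13 is used crude because electron-rich ortho-hydroxybenzyl alcohols ionise easily.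

Step 10
Reactants: 13 2-{(1R)-1-[2,4-bis(benzyloxy)-6-hydroxy-5-(1-hydroxyprop-2-yn-1-yl)-3-methylphenyl]-2-methylpropyl}-3-hydroxy-5-methoxy-4,4,6-trimethylcyclohexa-2,5-dien-1-one
Product: 15 5,7-bis(benzyloxy)-8-[(1R)-1-(2-hydroxy-4-methoxy-3,3,5-trimethyl-6-oxocyclohexa-1,4-dien-1-yl)-2-methylpropyl]-6-methyl-4H-chromen-4-one, via ynone 14 (not isolated)
Conditions: MnO2 (20 equiv), CH2Cl2, rt; filter; K2CO3 (2.5 equiv), acetone, rt
Reagents that add atoms: none
Why: MnO2 oxidation of a benzylic propargylic alcohol, which is much faster than oxidation of the hydrogen-bonded phenol, followed by 6-endo-dig oxa-Michael addition of the O-1 phenoxide to the terminal ynone. Only O-1 is free, so the pyranone can close in one direction only.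

Step 11
Reactants: 15 5,7-bis(benzyloxy)-8-[(1R)-1-(2-hydroxy-4-methoxy-3,3,5-trimethyl-6-oxocyclohexa-1,4-dien-1-yl)-2-methylpropyl]-6-methyl-4H-chromen-4-one; 16 phenylboronic acid
Product: 17 (2S)-5,7-bis(benzyloxy)-8-[(1R)-1-(2-hydroxy-4-methoxy-3,3,5-trimethyl-6-oxocyclohexa-1,4-dien-1-yl)-2-methylpropyl]-6-methyl-2-phenyl-2,3-dihydro-4H-chromen-4-one
Conditions: 16 (2.5 equiv), Pd(OCOCF3)2 (10 mol%), (R)-t-BuPyOx (12 mol%), NH4PF6 (30 mol%), H2O (5 equiv), ClCH2CH2Cl, 55 °C, under argon
Reagents that add atoms: none
Why: Asymmetric conjugate addition of an arylboronic acid to a chromone, catalysed by cationic divalent palladium with a chiral pyridine-oxazoline ligand; transmetalation gives a phenylpalladium species, enantio-determining insertion of C-2=C-3 places phenyl on C-2, and water protonates the palladium enolate. C-2 is set (S) by the ligand, the methine being too remote to interfere much, and the non-basic medium tolerates the acidic ring D enol and cannot open the flavanone.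

Step 12
Reactants: 17 (2S)-5,7-bis(benzyloxy)-8-[(1R)-1-(2-hydroxy-4-methoxy-3,3,5-trimethyl-6-oxocyclohexa-1,4-dien-1-yl)-2-methylpropyl]-6-methyl-2-phenyl-2,3-dihydro-4H-chromen-4-one
Product: 18 (2S)-5,7-dihydroxy-8-[(1R)-1-(2-hydroxy-4-methoxy-3,3,5-trimethyl-6-oxocyclohexa-1,4-dien-1-yl)-2-methylpropyl]-6-methyl-2-phenyl-2,3-dihydro-4H-chromen-4-one (CNP0320113.1)
Conditions: H2 (1 atm), 10% Pd/C, EtOAc, rt; stopped at full debenzylation
Reagents that add atoms: none
Why: Hydrogenolysis of the two aryl benzyl ethers under neutral conditions; they cleave faster than the C-2–O bond of the flavanone, and the aryl ketone and the tetrasubstituted ring D alkenes are not reduced at ambient pressure. Neither stereocentre is affected.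

## Compound list

1 | 2-methylphloroglucinol (2-methylbenzene-1,3,5-triol) | Cc1c(O)cc(O)cc1O | starting material
2 | ethyl 4-methyl-3-oxopentanoate | CCOC(=O)CC(=O)C(C)C | starting material
3 | 5,7-dihydroxy-6-methyl-4-(propan-2-yl)-2H-chromen-2-one | CC(C)C1=CC(=O)Oc2cc(O)c(C)c(O)c12 | intermediate
4 | 5,7-bis(benzyloxy)-6-methyl-4-(propan-2-yl)-2H-chromen-2-one | CC(C)C1=CC(=O)Oc2cc(OCc3ccccc3)c(C)c(OCc3ccccc3)c12 | intermediate
5 | (4R)-5,7-bis(benzyloxy)-6-methyl-4-(propan-2-yl)-3,4-dihydro-2H-chromen-2-one | CC(C)[C@H]1CC(=O)Oc2cc(OCc3ccccc3)c(C)c(OCc3ccccc3)c12 | intermediate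
6 | methyl 3-oxopentanoate | CCC(=O)CC(=O)OC | starting material
7 | methyl 2,2-dimethyl-3-oxopentanoate | CCC(=O)C(C)(C)C(=O)OC | intermediate
8 | methyl (7R)-7-[2,4-bis(benzyloxy)-6-hydroxy-3-methylphenyl]-2,2,4,8-tetramethyl-3,5-dioxononanoate (C-4 epimers) | COC(=O)C(C)(C)C(=O)C(C)C(=O)C[C@@H](c1c(O)cc(OCc2ccccc2)c(C)c1OCc1ccccc1)C(C)C | intermediate
9 | 2-{(1R)-1-[2,4-bis(benzyloxy)-6-hydroxy-3-methylphenyl]-2-methylpropyl}-3,5-dihydroxy-4,4,6-trimethylcyclohexa-2,5-dien-1-one | OC1=C(C)C(=O)C([C@@H](c2c(O)cc(OCc3ccccc3)c(C)c2OCc2ccccc2)C(C)C)=C(O)C1(C)C | intermediate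
10 | 2-{(1R)-1-[2,4-bis(benzyloxy)-6-hydroxy-3-methylphenyl]-2-methylpropyl}-3-hydroxy-5-methoxy-4,4,6-trimethylcyclohexa-2,5-dien-1-one | COC1=C(C)C(=O)C([C@@H](c2c(O)cc(OCc3ccccc3)c(C)c2OCc2ccccc2)C(C)C)=C(O)C1(C)C | intermediate
11 | 2-{(1R)-1-[2,4-bis(benzyloxy)-6-hydroxy-5-(hydroxymethyl)-3-methylphenyl]-2-methylpropyl}-3-hydroxy-5-methoxy-4,4,6-trimethylcyclohexa-2,5-dien-1-one | COC1=C(C)C(=O)C([C@@H](c2c(O)c(CO)c(OCc3ccccc3)c(C)c2OCc2ccccc2)C(C)C)=C(O)C1(C)C | intermediate (not isolated)
12 | 4,6-bis(benzyloxy)-2-hydroxy-3-[(1R)-1-(2-hydroxy-4-methoxy-3,3,5-trimethyl-6-oxocyclohexa-1,4-dien-1-yl)-2-methylpropyl]-5-methylbenzaldehyde | COC1=C(C)C(=O)C([C@@H](c2c(O)c(C=O)c(OCc3ccccc3)c(C)c2OCc2ccccc2)C(C)C)=C(O)C1(C)C | intermediate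
13 | 2-{(1R)-1-[2,4-bis(benzyloxy)-6-hydroxy-5-(1-hydroxyprop-2-yn-1-yl)-3-methylphenyl]-2-methylpropyl}-3-hydroxy-5-methoxy-4,4,6-trimethylcyclohexa-2,5-dien-1-one (carbinol epimers) | COC1=C(C)C(=O)C([C@@H](c2c(O)c(C(O)C#C)c(OCc3ccccc3)c(C)c2OCc2ccccc2)C(C)C)=C(O)C1(C)C | intermediate
14 | 2-{(1R)-1-[2,4-bis(benzyloxy)-6-hydroxy-3-methyl-5-(prop-2-ynoyl)phenyl]-2-methylpropyl}-3-hydroxy-5-methoxy-4,4,6-trimethylcyclohexa-2,5-dien-1-one | COC1=C(C)C(=O)C([C@@H](c2c(O)c(C(=O)C#C)c(OCc3ccccc3)c(C)c2OCc2ccccc2)C(C)C)=C(O)C1(C)C | intermediate (not isolated)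
15 | 5,7-bis(benzyloxy)-8-[(1R)-1-(2-hydroxy-4-methoxy-3,3,5-trimethyl-6-oxocyclohexa-1,4-dien-1-yl)-2-methylpropyl]-6-methyl-4H-chromen-4-one | COC1=C(C)C(=O)C([C@@H](c2c(OCc3ccccc3)c(C)c(OCc3ccccc3)c3c2OC=CC3=O)C(C)C)=C(O)C1(C)C | intermediate
16 | phenylboronic acid | OB(O)c1ccccc1 | starting material
17 | (2S)-5,7-bis(benzyloxy)-8-[(1R)-1-(2-hydroxy-4-methoxy-3,3,5-trimethyl-6-oxocyclohexa-1,4-dien-1-yl)-2-methylpropyl]-6-methyl-2-phenyl-2,3-dihydro-4H-chromen-4-one | COC1=C(C)C(=O)C([C@@H](c2c(OCc3ccccc3)c(C)c(OCc3ccccc3)c3c2O[C@H](c2ccccc2)CC3=O)C(C)C)=C(O)C1(C)C | intermediate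
18 | (2S)-5,7-dihydroxy-8-[(1R)-1-(2-hydroxy-4-methoxy-3,3,5-trimethyl-6-oxocyclohexa-1,4-dien-1-yl)-2-methylpropyl]-6-methyl-2-phenyl-2,3-dihydro-4H-chromen-4-one (CNP0320113.1) | COC1=C(C)C(=O)C([C@@H](c2c(O)c(C)c(O)c3c2O[C@H](c2ccccc2)CC3=O)C(C)C)=C(O)C1(C)C | target

## Step count and least certain steps

Total: 12 steps. Longest linear sequence: 11 steps (1 to 18 through steps 1–3 and 5–12); step 4 is a one-step side branch that prepares 7.

**Step 3 (key step).** What may go wrong: slow hydrocupration of the hindered alkene (branched β-substituent, peri benzyloxy group), insufficient facial selectivity, and further reduction of the aryl lactone carbonyl once the product is released by the alcohol. Material reduced at the carbonyl can be brought back to 5 by a mild oxidation (Ag2CO3 on Celite), because the stereocentre is not involved.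

Fallback, from 4 back to 5:
- Ring opening of 4 with NaOH in MeOH–H2O gives the sodium salt of (2Z)-3-[2,4-bis(benzyloxy)-6-hydroxy-3-methylphenyl]-4-methylpent-2-enoic acid F1.
- Asymmetric hydrogenation of this carboxylate with a chiral ruthenium or rhodium bisphosphine catalyst (for example Ru(OAc)2[(R)-BINAP], or [Rh(cod)2]BF4 with a ferrocenyl bisphosphine, H2, MeOH) gives (3R)-3-[2,4-bis(benzyloxy)-6-hydroxy-3-methylphenyl]-4-methylpentanoic acid F2.
- Acidification with gentle warming closes the lactone to 5.

Here the carboxylate, not the lactone, binds the metal and dihydrogen replaces the silane, so the carbonyl cannot be over-reduced; benzyl ethers survive homogeneous hydrogenation.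

**Step 7.** What may go wrong: methylation at O-1′ or O-3′ instead of O-5′, or double methylation, because the small methyl electrophile discriminates only moderately between the three enol oxygens. Wrong isomers can be returned to 9 by LiOH hydrolysis and resubmitted.

Fallback, from 9 back to 10:
- Sulfonylation with 2,4,6-triisopropylbenzenesulfonyl chloride (1.0 equiv, Et3N, CH2Cl2, −40 °C) is selected by the bulk of the electrophile for the least hindered enol oxygen. It gives the 5′-O-(2,4,6-triisopropylbenzenesulfonyl) derivative F10 of 9.
- NaOMe in MeOH then replaces the sulfonate at C-5′ by addition–elimination to give 10.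

The regiochemistry is thus decided by a much larger reagent and the methoxy group enters as a nucleophile at carbon.

**Step 6.** What may go wrong: slow closure onto the hindered ester next to the quaternary carbon, competing O-cyclisation to an enol lactone, or retro-Claisen cleavage of the β-diketone by the methoxide set free.

Fallback, from 7 and 5 back to 9, with the order of the two bond formations reversed:
- Saponification of 7 (LiOH, THF–H2O, 0 °C) gives 2,2-dimethyl-3-oxopentanoic acid F7.
- Oxalyl chloride with catalytic DMF gives 2,2-dimethyl-3-oxopentanoyl chloride F8.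
- The lithium enolate of 5 (LiN(SiMe3)2, THF, −78 °C) is C-acylated with F8 to give (4S)-5,7-bis(benzyloxy)-3-(2,2-dimethyl-3-oxopentanoyl)-6-methyl-4-(propan-2-yl)-3,4-dihydro-2H-chromen-2-one F9.
- KOt-Bu in THF closes ring D by attack of the ethyl ketone enolate on the aryl lactone carbonyl, with release of the phenoxide, to give 9.

In this order the ring closure uses the activated aryl ester as electrophile and the hindered bond is made intermolecularly with an acid chloride.

**Step 11.** What may go wrong: low conversion at the crowded, electron-rich chromone, protodeboronation outrunning insertion, or erosion of facial selectivity.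

Fallback, from 12 back to 17, forming the O-1–C-2 bond instead of the C-2–phenyl bond:
- Addition of (E)-PhCH=CHMgBr to 12 gives the allylic alcohol 2-{(1R)-1-[2,4-bis(benzyloxy)-6-hydroxy-5-[(2E)-1-hydroxy-3-phenylprop-2-en-1-yl]-3-methylphenyl]-2-methylpropyl}-3-hydroxy-5-methoxy-4,4,6-trimethylcyclohexa-2,5-dien-1-one F11.
- MnO2 oxidation gives the 2′-hydroxychalcone 2-{(1R)-1-[2,4-bis(benzyloxy)-6-hydroxy-3-methyl-5-[(2E)-3-phenylprop-2-enoyl]phenyl]-2-methylpropyl}-3-hydroxy-5-methoxy-4,4,6-trimethylcyclohexa-2,5-dien-1-one F12.
- Oxa-Michael cyclisation (NaOAc, EtOH, reflux, or a quinine-derived thiourea with one extra equivalent of base to neutralise the ring D enol) gives 17 together with its (2R) epimer F13.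
- The two are diastereomers and are separated; F13 is reopened to F12 with KOH in MeOH and recycled.

**Step 1.** What may go wrong: lactonisation onto a hydroxyl next to the methyl group may dominate, so that the required isomer is the minor one and its separation is laborious.

Fallback, from 1 back to 4 with the regiochemistry fixed by symmetry:
- Silylation of the least hindered hydroxyl of 1 (i-Pr3SiCl, imidazole, DMF, −20 °C) gives 2-methyl-5-[(triisopropylsilyl)oxy]benzene-1,3-diol F3.
- Benzylation (BnBr, K2CO3, acetone) gives [3,5-bis(benzyloxy)-4-methylphenoxy]triisopropylsilane F4.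
- Bu4NF gives 3,5-bis(benzyloxy)-4-methylphenol F5.
- Esterification with 4-methylpent-2-ynoic acid (DCC, DMAP) gives 3,5-bis(benzyloxy)-4-methylphenyl 4-methylpent-2-ynoate F6.
- Intramolecular hydroarylation catalysed by Ph3PAuCl/AgOTf closes the coumarin at either of the two equivalent ortho positions to give 4.

## Further compounds

F1 | step 3 | (2Z)-3-[2,4-bis(benzyloxy)-6-hydroxy-3-methylphenyl]-4-methylpent-2-enoic acid | CC(C)/C(=C/C(=O)O)c1c(O)cc(OCc2ccccc2)c(C)c1OCc1ccccc1
F2 | step 3 | (3R)-3-[2,4-bis(benzyloxy)-6-hydroxy-3-methylphenyl]-4-methylpentanoic acid | OC(=O)C[C@@H](c1c(O)cc(OCc2ccccc2)c(C)c1OCc1ccccc1)C(C)C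
F3 | step 1 | 2-methyl-5-[(triisopropylsilyl)oxy]benzene-1,3-diol | Cc1c(O)cc(O[Si](C(C)C)(C(C)C)C(C)C)cc1O
F4 | step 1 | [3,5-bis(benzyloxy)-4-methylphenoxy]triisopropylsilane | Cc1c(OCc2ccccc2)cc(O[Si](C(C)C)(C(C)C)C(C)C)cc1OCc1ccccc1
F5 | step 1 | 3,5-bis(benzyloxy)-4-methylphenol | Cc1c(OCc2ccccc2)cc(O)cc1OCc1ccccc1
F6 | step 1 | 3,5-bis(benzyloxy)-4-methylphenyl 4-methylpent-2-ynoate | CC(C)C#CC(=O)Oc1cc(OCc2ccccc2)c(C)c(OCc2ccccc2)c1
F7 | step 6 | 2,2-dimethyl-3-oxopentanoic acid | CCC(=O)C(C)(C)C(=O)O
F8 | step 6 | 2,2-dimethyl-3-oxopentanoyl chloride | CCC(=O)C(C)(C)C(=O)Cl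
F9 | step 6 | (4S)-5,7-bis(benzyloxy)-3-(2,2-dimethyl-3-oxopentanoyl)-6-methyl-4-(propan-2-yl)-3,4-dihydro-2H-chromen-2-one (C-3 epimers) | CCC(=O)C(C)(C)C(=O)C1C(=O)Oc2cc(OCc3ccccc3)c(C)c(OCc3ccccc3)c2[C@H]1C(C)C
F10 | step 7 | 4-{(1R)-1-[2,4-bis(benzyloxy)-6-hydroxy-3-methylphenyl]-2-methylpropyl}-5-hydroxy-2,6,6-trimethyl-3-oxocyclohexa-1,4-dien-1-yl 2,4,6-triisopropylbenzenesulfonate | CC(C)c1cc(C(C)C)c(S(=O)(=O)OC2=C(C)C(=O)C([C@@H](c3c(O)cc(OCc4ccccc4)c(C)c3OCc3ccccc3)C(C)C)=C(O)C2(C)C)c(C(C)C)c1
F11 | step 11 | 2-{(1R)-1-[2,4-bis(benzyloxy)-6-hydroxy-5-[(2E)-1-hydroxy-3-phenylprop-2-en-1-yl]-3-methylphenyl]-2-methylpropyl}-3-hydroxy-5-methoxy-4,4,6-trimethylcyclohexa-2,5-dien-1-one (carbinol epimers) | COC1=C(C)C(=O)C([C@@H](c2c(O)c(C(O)/C=C/c3ccccc3)c(OCc3ccccc3)c(C)c2OCc2ccccc2)C(C)C)=C(O)C1(C)C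
F12 | step 11 | 2-{(1R)-1-[2,4-bis(benzyloxy)-6-hydroxy-3-methyl-5-[(2E)-3-phenylprop-2-enoyl]phenyl]-2-methylpropyl}-3-hydroxy-5-methoxy-4,4,6-trimethylcyclohexa-2,5-dien-1-one | COC1=C(C)C(=O)C([C@@H](c2c(O)c(C(=O)/C=C/c3ccccc3)c(OCc3ccccc3)c(C)c2OCc2ccccc2)C(C)C)=C(O)C1(C)C
F13 | step 11 | (2R)-5,7-bis(benzyloxy)-8-[(1R)-1-(2-hydroxy-4-methoxy-3,3,5-trimethyl-6-oxocyclohexa-1,4-dien-1-yl)-2-methylpropyl]-6-methyl-2-phenyl-2,3-dihydro-4H-chromen-4-one | COC1=C(C)C(=O)C([C@@H](c2c(OCc3ccccc3)c(C)c(OCc3ccccc3)c3c2O[C@@H](c2ccccc2)CC3=O)C(C)C)=C(O)C1(C)C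
A1 | alternative 1 | 3-(benzyloxy)-2-methylcyclobut-2-en-1-one | CC1=C(OCc2ccccc2)CC1=O
A2 | alternative 1 | 3-(benzyloxy)-5-methoxy-4,4,6-trimethyl-2-{(3R)-2-methyl-5-[(triisopropylsilyl)oxy]pent-4-yn-3-yl}cyclohexa-2,5-dien-1-one | COC1=C(C)C(=O)C([C@@H](C#CO[Si](C(C)C)(C(C)C)C(C)C)C(C)C)=C(OCc2ccccc2)C1(C)C
A3 | alternative 1 | 3-(benzyloxy)-2-{(1R)-1-[4-(benzyloxy)-6-hydroxy-3-methyl-2-[(triisopropylsilyl)oxy]phenyl]-2-methylpropyl}-5-methoxy-4,4,6-trimethylcyclohexa-2,5-dien-1-one | COC1=C(C)C(=O)C([C@@H](c2c(O[Si](C(C)C)(C(C)C)C(C)C)c(C)c(OCc3ccccc3)cc2O)C(C)C)=C(OCc2ccccc2)C1(C)C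
A4 | alternative 2 | (2S)-5,7-bis(benzyloxy)-8-{(1E,3R)-3-[(5-methoxy-4,6,6-trimethyl-3-oxocyclohexa-1,4-dien-1-yl)oxy]-2-methyl-3-(trimethylsilyl)prop-1-en-1-yl}-6-methyl-2-phenyl-2,3-dihydro-4H-chromen-4-one | COC1=C(C)C(=O)C=C(O[C@H]([Si](C)(C)C)/C(C)=C/c2c(OCc3ccccc3)c(C)c(OCc3ccccc3)c3c2O[C@H](c2ccccc2)CC3=O)C1(C)C
A5 | alternative 2 | (2S)-5,7-bis(benzyloxy)-8-[(2E)-1-(2-hydroxy-4-methoxy-3,3,5-trimethyl-6-oxocyclohexa-1,4-dien-1-yl)-2-methyl-3-(trimethylsilyl)prop-2-en-1-yl]-6-methyl-2-phenyl-2,3-dihydro-4H-chromen-4-one, methine configured as in the target | COC1=C(C)C(=O)C([C@@H](c2c(OCc3ccccc3)c(C)c(OCc3ccccc3)c3c2O[C@H](c2ccccc2)CC3=O)/C(C)=C/[Si](C)(C)C)=C(O)C1(C)C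
A6 | alternative 3 | 2-{1-[2,4-bis(benzyloxy)-6-(methoxymethoxy)-3-methylphenyl]-2-methylpropyl}-5-methoxy-4,6-dimethylbenzene-1,3-diol, methine configured as in the target | COc1c(C)c(O)c([C@@H](c2c(OCc3ccccc3)c(C)c(OCc3ccccc3)cc2OCOC)C(C)C)c(O)c1C
A7 | alternative 3 | 2-{(1R)-1-[2,4-bis(benzyloxy)-6-(methoxymethoxy)-3-methylphenyl]-2-methylpropyl}-3-hydroxy-5-methoxy-4,4,6-trimethylcyclohexa-2,5-dien-1-one | COC1=C(C)C(=O)C([C@@H](c2c(OCc3ccccc3)c(C)c(OCc3ccccc3)cc2OCOC)C(C)C)=C(O)C1(C)C
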